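**Strategy.** Labdane numbering is used. Ring A (C1–C5, C10) is disconnected at C1–C10 and C4–C5: the methyl-bearing quaternary C10 beside ring-fusion C5, together with the methyl-bearing C4, is the retron of a Robinson annulation once a C3 carbonyl and a C4=C5 double bond are reinstated. In one base-mediated operation ethyl vinyl ketone is joined to an enantiopure 2-methyl-3-vinyl-4-ketal cyclohexanone (ring B, C8 masked, C9 vinyl as side-chain handle) by Michael addition (C1–C10) and aldol condensation (C4–C5); the C9 vinyl group directs the new C10 centre. Reductive hydroxymethylation of the enone then sets C5 and C4, and hydroboration–Suzuki coupling, dehydrogenation and methylenation complete the target.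

Key step: step 4

Remark: compounds 1, 2, 6 and 14 are taken as catalogue chemicals; in the Why lines labdane numbering is used (ring A = C1–C5 and C10, ring B = C5–C10, side chain C11–C16).

Step 1
Reactants: 1 1,4-dioxaspiro[4.5]deca-6,9-dien-8-one; 2 potassium ethenyltrifluoroborate
Product: 3 (10R)-10-ethenyl-1,4-dioxaspiro[4.5]dec-6-en-8-one
Conditions: [Rh(cod)2]BF4 (3 mol%), (R)-BINAP (3.3 mol%), Et3N, toluene/H2O, 25 °C
Reagents that add atoms: none
Why: Hayashi–Miyaura rhodium-catalysed asymmetric conjugate addition of an alkenyltrifluoroborate to a quinone monoketal, a documented substrate class, in which the (R)-BINAP complex of monovalent rhodium should, by the usual facial model for cyclohexenones, deliver the vinyl group so that C9 is set as (R), while the spiroketal slows a second addition.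

Step 2
Reactants: 3 (10R)-10-ethenyl-1,4-dioxaspiro[4.5]dec-6-en-8-one
Product: 4 (9S,10S)-10-ethenyl-9-methyl-1,4-dioxaspiro[4.5]dec-6-en-8-one
Conditions: LiN(i-Pr)2 (1.05 equiv), THF, −78 °C; MeI, −78 to −20 °C
Reagents that add atoms: iodomethane, CI
Why: Kinetic α'-enolate alkylation of a cyclohexenone, in which only C10 can be deprotonated because the other flank is the C6=C7 double bond and the ketal carbon carries no hydrogen, and the methyl group should enter anti to the adjacent vinyl group (trans), a centre that is re-enolised in step 4.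

Step 3
Reactants: 4 (9S,10S)-10-ethenyl-9-methyl-1,4-dioxaspiro[4.5]dec-6-en-8-one
Product: 5 (6S,7S)-6-ethenyl-7-methyl-1,4-dioxaspiro[4.5]decan-8-one
Conditions: [(Ph3P)CuH]6 (0.25 equiv), H2O (2 equiv), THF, rt
Reagents that add atoms: none
Why: Copper hydride conjugate reduction (Stryker type) should saturate the electron-poor C6=C7 bond chemoselectively and leave the isolated vinyl group and the ketal untouched; no stereocentre is formed.

Step 4
Reactants: 5 (6S,7S)-6-ethenyl-7-methyl-1,4-dioxaspiro[4.5]decan-8-one; 6 pent-1-en-3-one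
Product: 8 (1'S,8a'S)-1'-ethenyl-5',8a'-dimethyl-3',4',8',8a'-tetrahydro-1'H-spiro[1,3-dioxolane-2,2'-naphthalen]-6'(7'H)-one, via Michael adduct 7 (not isolated)
Conditions: KOH (0.3 equiv), EtOH, 0 °C to rt; then reflux
Reagents that add atoms: none
Why: Catalytic hydroxide equilibrates the enolates of 5 and the more substituted C10 enolate adds to ethyl vinyl ketone (Michael addition, C1–C10); proton transfer gives the ethyl ketone enolate, whose C4 carbon attacks the ring carbonyl C5 (intramolecular aldol, C4–C5), and E1cB loss of water on heating should deliver the C4=C5 enone. The closest known reaction type is the Robinson annulation of 2,3-disubstituted cyclohexanones with alkyl vinyl ketones, as used for eudesmane and eremophilane decalins. Ring A is closed by a 6-(enolexo)-exo-trig aldol addition. The only new stereocentre, quaternary C10, is controlled by C9: allylic strain with the C10 methyl places the vinyl group pseudoaxial and the acceptor should approach the enolate face anti to it, so that C1 ends trans and the methyl cis to the vinyl group. The step needs regioselectivity for C10 over C6, which the greater stability of the tetrasubstituted enolate under protic, reversible conditions should secure, and it needs the ketal and the vinyl group to be inert to base, which they are.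

Step 5
Reactants: 8 (1'S,8a'S)-1'-ethenyl-5',8a'-dimethyl-3',4',8',8a'-tetrahydro-1'H-spiro[1,3-dioxolane-2,2'-naphthalen]-6'(7'H)-one
Product: 10 (1'S,4a'S,5'S,8a'R)-1'-ethenyl-5'-(hydroxymethyl)-5',8a'-dimethyloctahydro-1'H-spiro[1,3-dioxolane-2,2'-naphthalen]-6'(5'H)-one, via lithium enolate 9 (not isolated)
Conditions: Li (2.2 equiv), t-BuOH (1 equiv), NH3(l)/THF, −78 °C; NH3 off, THF; CH2O (g), −78 to −30 °C; NH4Cl aq
Reagents that add atoms: formaldehyde, C=O
Why: Stork reductive alkylation of an enone, in which dissolving-metal reduction should protonate C5 axially to give the trans ring fusion (H5 anti to the C10 methyl) and the regiodefined C3 enolate should be hydroxymethylated at C4 on the face opposite the axial C10 methyl, leaving CH2OH equatorial and the C4 methyl axial.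

Step 6
Reactants: 10 (1'S,4a'S,5'S,8a'R)-1'-ethenyl-5'-(hydroxymethyl)-5',8a'-dimethyloctahydro-1'H-spiro[1,3-dioxolane-2,2'-naphthalen]-6'(5'H)-one
Product: 11 [(1'S,4a'S,5'S,8a'R)-1'-ethenyl-5',8a'-dimethyl-6'-oxooctahydro-1'H-spiro[1,3-dioxolane-2,2'-naphthalen]-5'-yl]methyl acetate
Conditions: Ac2O, pyridine, DMAP (cat.), CH2Cl2, 0 °C to rt
Reagents that add atoms: acetic anhydride, CC(=O)OC(C)=O
Why: DMAP-catalysed acetylation of the primary neopentyl alcohol installs the acetate of the target and removes the retro-aldol liability of the β-hydroxy ketone; no stereocentre is touched.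

Step 7
Reactants: 11 [(1'S,4a'S,5'S,8a'R)-1'-ethenyl-5',8a'-dimethyl-6'-oxooctahydro-1'H-spiro[1,3-dioxolane-2,2'-naphthalen]-5'-yl]methyl acetate
Product: 13 [(1'S,4a'S,5'S,8a'R)-1'-ethenyl-5',8a'-dimethyloctahydro-1'H-spiro[1,3-dioxolane-2,2'-naphthalen]-5'-yl]methyl acetate, via tosylhydrazone 12 (not isolated)
Conditions: TsNHNH2, EtOH, 70 °C; solvent switch; catecholborane, CHCl3, 0 °C to rt; NaOAc·3H2O, reflux
Reagents that add atoms: none
Why: Kabalka variant of the Caglioti tosylhydrazone reduction, in which catecholborane reduces the C=N bond and the derived diazene loses sulfinate and N2 to leave CH2 at C3 under nearly neutral conditions that should spare the acetate, the ketal and the vinyl group.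

Step 8
Reactants: 14 methyl 3-oxobutanoate
Product: 15 methyl (2E)-3-(trifluoromethylsulfonyloxy)but-2-enoate
Conditions: Tf2O, 25% aq Me4NOH, hexanes, 5 °C to rt
Reagents that add atoms: trifluoromethanesulfonic anhydride, O=S(=O)(OS(=O)(=O)C(F)(F)F)C(F)(F)F
Why: Stereoselective enol triflation of a β-keto ester under non-chelating biphasic conditions (tetraalkylammonium hydroxide), which is known to favour the (E)-enol triflate with OTf trans to the ester.

Step 9
Reactants: 13 [(1'S,4a'S,5'S,8a'R)-1'-ethenyl-5',8a'-dimethyloctahydro-1'H-spiro[1,3-dioxolane-2,2'-naphthalen]-5'-yl]methyl acetate; 15 methyl (2E)-3-(trifluoromethylsulfonyloxy)but-2-enoate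
Product: 17 methyl (2E)-5-[(1'S,4a'S,5'S,8a'R)-5'-(acetoxymethyl)-5',8a'-dimethyloctahydro-1'H-spiro[1,3-dioxolane-2,2'-naphthalen]-1'-yl]-3-methylpent-2-enoate, via alkylborane 16 (not isolated)
Conditions: 9-BBN-H (1.5 equiv), THF, 0 to 40 °C; then 15, Pd(dppf)Cl2 (5 mol%), K3PO4 (3 M aq), DMF, rt
Reagents that add atoms: none
Why: Anti-Markovnikov hydroboration of the monosubstituted vinyl group with 9-BBN followed by B-alkyl Suzuki–Miyaura coupling, which proceeds with retention at the enol triflate and so should fix the (E)-trisubstituted enoate and complete the side chain.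

Step 10
Reactants: 17 methyl (2E)-5-[(1'S,4a'S,5'S,8a'R)-5'-(acetoxymethyl)-5',8a'-dimethyloctahydro-1'H-spiro[1,3-dioxolane-2,2'-naphthalen]-1'-yl]-3-methylpent-2-enoate
Product: 18 methyl (2E)-5-[(1S,4aS,5S,8aR)-5-(acetoxymethyl)-5,8a-dimethyl-2-oxodecahydronaphthalen-1-yl]-3-methylpent-2-enoate
Conditions: 1 M HCl, THF, 40 °C
Reagents that add atoms: water, O
Why: Acid-catalysed ketal hydrolysis unmasks the C8 ketone, and although C9 becomes epimerisable its side chain already sits in the favoured equatorial position and both esters should tolerate the dilute acid.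

Step 11
Reactants: 18 methyl (2E)-5-[(1S,4aS,5S,8aR)-5-(acetoxymethyl)-5,8a-dimethyl-2-oxodecahydronaphthalen-1-yl]-3-methylpent-2-enoate
Product: 20 methyl (2E)-5-[(1S,4aS,5S,8aR)-5-(acetoxymethyl)-5,8a-dimethyl-2-oxo-1,2,4a,5,6,7,8,8a-octahydronaphthalen-1-yl]-3-methylpent-2-enoate, via silyl enol ether 19 (not isolated)
Conditions: LiN(SiMe3)2 (1.05 equiv), Me3SiCl, THF, −78 °C; then Pd(OAc)2 (1.05 equiv), MeCN, rt
Reagents that add atoms: none
Why: Saegusa–Ito oxidation, in which kinetic deprotonation should occur at the unhindered C7 methylene and not at the tertiary C9–H beside quaternary C10 or at the less acidic esters, and the enolate of divalent palladium undergoes β-hydride elimination to the C6=C7 enone.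

Step 12
Reactants: 20 methyl (2E)-5-[(1S,4aS,5S,8aR)-5-(acetoxymethyl)-5,8a-dimethyl-2-oxo-1,2,4a,5,6,7,8,8a-octahydronaphthalen-1-yl]-3-methylpent-2-enoate
Product: 21 methyl (2E)-5-[(1R,4aS,5S,8aS)-5-(acetoxymethyl)-5,8a-dimethyl-2-methylidene-1,2,4a,5,6,7,8,8a-octahydronaphthalen-1-yl]-3-methylpent-2-enoate
Conditions: Zn, CH2Br2, TiCl4, THF/CH2Cl2, 0 °C to rt
Reagents that add atoms: dibromomethane, BrCBr
Why: Takai–Lombardo methylenation with the non-basic zinc–titanium methylene reagent should convert the hindered conjugated C8 ketone into the exocyclic methylene of the s-trans diene without epimerising C9 and without touching the two esters.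

**Compound list**

1 | 1,4-dioxaspiro[4.5]deca-6,9-dien-8-one (p-benzoquinone monoethylene ketal) | O=C1C=CC2(OCCO2)C=C1 | starting material
2 | potassium ethenyltrifluoroborate | [K+].C=C[B-](F)(F)F | starting material
3 | (10R)-10-ethenyl-1,4-dioxaspiro[4.5]dec-6-en-8-one | C12(OCCO1)C=CC(=O)C[C@@H]2C=C | intermediate
4 | (9S,10S)-10-ethenyl-9-methyl-1,4-dioxaspiro[4.5]dec-6-en-8-one (methyl trans to vinyl) | C12(OCCO1)C=CC(=O)[C@@H](C)[C@@H]2C=C | intermediate
5 | (6S,7S)-6-ethenyl-7-methyl-1,4-dioxaspiro[4.5]decan-8-one (methyl trans to vinyl) | C12(OCCO1)CCC(=O)[C@@H](C)[C@@H]2C=C | intermediate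
6 | pent-1-en-3-one (ethyl vinyl ketone) | C=CC(=O)CC | starting material
7 | (6S,7S)-6-ethenyl-7-methyl-7-(3-oxopentyl)-1,4-dioxaspiro[4.5]decan-8-one (oxopentyl chain trans to vinyl) | C12(OCCO1)CCC(=O)[C@@](C)(CCC(=O)CC)[C@@H]2C=C | intermediate (not isolated)
8 | (1'S,8a'S)-1'-ethenyl-5',8a'-dimethyl-3',4',8',8a'-tetrahydro-1'H-spiro[1,3-dioxolane-2,2'-naphthalen]-6'(7'H)-one (vinyl cis to the angular methyl) | C12(OCCO1)CCC3=C(C)C(=O)CC[C@@]3(C)[C@@H]2C=C | intermediate
9 | lithium 1'-ethenyl-5',8a'-dimethyl-1',3',4',4a',8',8a'-hexahydro-7'H-spiro[1,3-dioxolane-2,2'-naphthalen]-6'-olate (trans-fused; H-4a' anti to the 8a' methyl) | C12(OCCO1)CC[C@@H]3C(C)=C([O-])CC[C@@]3(C)[C@@H]2C=C.[Li+] | intermediate (not isolated)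
10 | (1'S,4a'S,5'S,8a'R)-1'-ethenyl-5'-(hydroxymethyl)-5',8a'-dimethyloctahydro-1'H-spiro[1,3-dioxolane-2,2'-naphthalen]-6'(5'H)-one (trans-fused; CH2OH anti to the 8a' methyl) | C12(OCCO1)CC[C@@H]3[C@@](C)(CO)C(=O)CC[C@@]3(C)[C@@H]2C=C | intermediate
11 | [(1'S,4a'S,5'S,8a'R)-1'-ethenyl-5',8a'-dimethyl-6'-oxooctahydro-1'H-spiro[1,3-dioxolane-2,2'-naphthalen]-5'-yl]methyl acetate | C12(OCCO1)CC[C@@H]3[C@@](C)(COC(C)=O)C(=O)CC[C@@]3(C)[C@@H]2C=C | intermediate
12 | 4-methylbenzenesulfonylhydrazone of ketone 11 (at C6') | C12(OCCO1)CC[C@@H]3[C@@](C)(COC(C)=O)C(=NNS(=O)(=O)c4ccc(C)cc4)CC[C@@]3(C)[C@@H]2C=C | intermediate (not isolated)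
13 | [(1'S,4a'S,5'S,8a'R)-1'-ethenyl-5',8a'-dimethyloctahydro-1'H-spiro[1,3-dioxolane-2,2'-naphthalen]-5'-yl]methyl acetate | C12(OCCO1)CC[C@@H]3[C@@](C)(COC(C)=O)CCC[C@@]3(C)[C@@H]2C=C | intermediate
14 | methyl 3-oxobutanoate | CC(=O)CC(=O)OC | starting material
15 | methyl (2E)-3-(trifluoromethylsulfonyloxy)but-2-enoate | C/C(OS(=O)(=O)C(F)(F)F)=C\C(=O)OC | intermediate
16 | 9-{2-[(1'S,4a'S,5'S,8a'R)-5'-(acetoxymethyl)-5',8a'-dimethyloctahydro-1'H-spiro[1,3-dioxolane-2,2'-naphthalen]-1'-yl]ethyl}-9-borabicyclo[3.3.1]nonane | C12(OCCO1)CC[C@@H]3[C@@](C)(COC(C)=O)CCC[C@@]3(C)[C@@H]2CCB4C5CCCC4CCC5 | intermediate (not isolated)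
17 | methyl (2E)-5-[(1'S,4a'S,5'S,8a'R)-5'-(acetoxymethyl)-5',8a'-dimethyloctahydro-1'H-spiro[1,3-dioxolane-2,2'-naphthalen]-1'-yl]-3-methylpent-2-enoate | C12(OCCO1)CC[C@@H]3[C@@](C)(COC(C)=O)CCC[C@@]3(C)[C@@H]2CC/C(C)=C/C(=O)OC | intermediate
18 | methyl (2E)-5-[(1S,4aS,5S,8aR)-5-(acetoxymethyl)-5,8a-dimethyl-2-oxodecahydronaphthalen-1-yl]-3-methylpent-2-enoate | O=C1CC[C@@H]2[C@@](C)(COC(C)=O)CCC[C@@]2(C)[C@@H]1CC/C(C)=C/C(=O)OC | intermediate
19 | trimethylsilyl enol ether of 18 (C2–OSiMe3, C2=C3 of the decalin) | C[Si](C)(C)OC1=CC[C@@H]2[C@@](C)(COC(C)=O)CCC[C@@]2(C)[C@@H]1CC/C(C)=C/C(=O)OC | intermediate (not isolated)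
20 | methyl (2E)-5-[(1S,4aS,5S,8aR)-5-(acetoxymethyl)-5,8a-dimethyl-2-oxo-1,2,4a,5,6,7,8,8a-octahydronaphthalen-1-yl]-3-methylpent-2-enoate | O=C1C=C[C@@H]2[C@@](C)(COC(C)=O)CCC[C@@]2(C)[C@@H]1CC/C(C)=C/C(=O)OC | intermediate
21 | methyl (2E)-5-[(1R,4aS,5S,8aS)-5-(acetoxymethyl)-5,8a-dimethyl-2-methylidene-1,2,4a,5,6,7,8,8a-octahydronaphthalen-1-yl]-3-methylpent-2-enoate | C=C1C=C[C@@H]2[C@@](C)(COC(C)=O)CCC[C@@]2(C)[C@@H]1CC/C(C)=C/C(=O)OC | target

**Step count and risks**

Total steps: 12. Longest linear sequence: 11 steps (steps 1–7 and 9–12); step 8 is a one-step side branch.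

Steps most likely to fail:

Step 4. The Michael addition may proceed through the less substituted C6 enolate, or the enone may polymerise faster than it is attacked at the crowded C10. The fallback sets out from 5, which is condensed with (S)-1-phenylethylamine (toluene, Dean–Stark) to the ketimine F1. Its secondary enamine tautomer should add to 6 only at the more substituted carbon (d'Angelo deracemising Michael addition), and the (S)-amine is expected to be the matched auxiliary for approach anti to the vinyl group. Aqueous AcOH and then NaOMe/MeOH in the same flask release the amine and close ring A through 7, so the route is rejoined at 8.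

Step 7. Hydrazone formation at the neopentyl C3 ketone may be slow, or the reduction may stop short of the methylene. The fallback sets out from 11: NaBH4 (MeOH, 0 °C) should give the equatorial C3 alcohol F2, 1,1'-thiocarbonyldiimidazole (DMAP, CH2Cl2, 40 °C) the imidazole-1-carbothioate F3, and Barton–McCombie deoxygenation (Bu3SnH, AIBN, toluene, 100 °C) returns to the route at 13.

Step 11. The amide base may also deprotonate the acetate or the γ-position of the enoate during enol silane formation, which would erode yield and alkene position. The fallback sets out from 18 and uses direct dehydrogenation with 2-iodoxybenzoic acid (DMSO/toluene, 70 °C), which needs no strong base; within the ring only C6–C7 can be dehydrogenated because C10 is quaternary. It returns to the route at 20 and makes no new compound.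

Further compounds
F1 | step 4 | (6S,7S)-6-ethenyl-7-methyl-N-[(1S)-1-phenylethyl]-1,4-dioxaspiro[4.5]decan-8-imine | C12(OCCO1)CCC(=N[C@@H](C)c3ccccc3)[C@@H](C)[C@@H]2C=C
F2 | step 7 | [(1'S,4a'S,5'S,6'R,8a'R)-1'-ethenyl-6'-hydroxy-5',8a'-dimethyloctahydro-1'H-spiro[1,3-dioxolane-2,2'-naphthalen]-5'-yl]methyl acetate (equatorial hydroxyl) | C12(OCCO1)CC[C@@H]3[C@@](C)(COC(C)=O)[C@H](O)CC[C@@]3(C)[C@@H]2C=C
F3 | step 7 | O-[(1'S,4a'S,5'S,6'R,8a'R)-5'-(acetoxymethyl)-1'-ethenyl-5',8a'-dimethyloctahydro-1'H-spiro[1,3-dioxolane-2,2'-naphthalen]-6'-yl] 1H-imidazole-1-carbothioate | C12(OCCO1)CC[C@@H]3[C@@](C)(COC(C)=O)[C@H](OC(=S)n4ccnc4)CC[C@@]3(C)[C@@H]2C=C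
F0 | step 11 | none | none
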